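**Retrosynthetic overview**
- The last bond made is C3′–CH2 of the hydroxyalkyl chain (B-alkyl Suzuki coupling of a 3′-bromo isoflavone with hydroborated 2-methylbut-3-en-2-ol), so the tertiary alcohol enters after every acidic step.
- The key disconnection is the O1–C2 bond of the pyranone: ring C is closed when a ring-A phenol adds to a β-(dimethylamino)enone whose C2 carbon comes from DMF-DMA.
- Which phenol closes decides 6- versus 8-prenyl: that oxygen is carried as its prenyl ether (the other two ring-A oxygens as MOM ethers), and a para-Claisen–Cope relay moves the prenyl group to the carbon para to it and frees only this oxygen.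
- The enone precursor is a deoxybenzoin from phloroglucinol and 2-(3-bromo-4-hydroxyphenyl)acetic acid (Friedel–Crafts C-acylation).
- Rings A and B are bought; ring C is the only ring formed (step 3).

Assumption: the target SMILES has no stereocentre and no E/Z-stereogenic double bond, so the compound is achiral and no step has to control configuration.

**Step 1**
Reactants: 1 phloroglucinol (benzene-1,3,5-triol); 2 2-(3-bromo-4-hydroxyphenyl)acetic acid
Product: 3 2-(3-bromo-4-hydroxyphenyl)-1-(2,4,6-trihydroxyphenyl)ethan-1-one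
Conditions: BF3·Et2O (solvent), 85 °C; then aq NaOAc
Reagents that add atoms: none
Why: BF3-promoted Friedel–Crafts C-acylation (Houben–Hoesch type) of the symmetric triphenol by the free arylacetic acid; the ketone is held as its BF2 chelate, which stops a second acylation, and no stereocentre is formed.

**Step 2**
Reactants: 3 2-(3-bromo-4-hydroxyphenyl)-1-(2,4,6-trihydroxyphenyl)ethan-1-one; 4 prenyl bromide (1-bromo-3-methylbut-2-ene)
Product: 6 2-[3-bromo-4-(methoxymethoxy)phenyl]-1-[2,4-bis(methoxymethoxy)-6-(3-methylbut-2-enyloxy)phenyl]ethan-1-one, via tris-MOM phenol 5 (not isolated)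
Conditions: MOMCl, i-Pr2NEt, DMF, 0 °C → rt; then K2CO3, 4, 45 °C
Reagents that add atoms: chloromethyl methyl ether (MOMCl), COCCl
Why: Two Williamson etherifications in one flask: with the amine base MOMCl caps the three free phenols and stops at the phenol hydrogen-bonded to the ketone (the usual outcome for phloroacylphenones; the two ortho phenols are equivalent, so no isomer can arise), and carbonate then O-prenylates this last phenol by SN2 at the primary allylic bromide.

**Step 3**
Reactants: 6 2-[3-bromo-4-(methoxymethoxy)phenyl]-1-[2,4-bis(methoxymethoxy)-6-(3-methylbut-2-enyloxy)phenyl]ethan-1-one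
Product: 9 3-[3-bromo-4-(methoxymethoxy)phenyl]-5,7-bis(methoxymethoxy)-6-(3-methylbut-2-enyl)-4H-chromen-4-one, via enaminone 7 (not isolated), via phenol enaminone 8 (not isolated)
Conditions: Me2NCH(OMe)2, PhMe, 100 °C; concentrate; PhNEt2, 200 °C
Reagents that add atoms: N,N-dimethylformamide dimethyl acetal (DMF-DMA), COC(OC)N(C)C
Why: Proposed new method: an aryl prenyl ether para-Claisen–Cope relay run on the β-(dimethylamino)enone 7 (from DMF-DMA condensation at the ketone CH2), so that the phenol it liberates closes ring C at once; at 200 °C the prenyl group shifts from oxygen to the ortho carbon ([3,3]) and on to the para carbon (Cope [3,3]), the dienone tautomerises to phenol 8, and this phenol, the only free OH in the molecule and by construction para to the prenyl group, adds to the enaminone carbon and expels Me2NH (6-endo addition–elimination), which forms the O1–C2 bond and fixes the 6-prenyl pattern without any stereocentre; the closest known reactions are the thermal para-Claisen–Cope rearrangement of 2-prenyloxy-4,6-bis(methoxymethoxy)aryl ketones and the DMF-DMA enaminone annulation of 2-hydroxydeoxybenzoins, each run as a separate operation and not as a relay on an enaminone.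

**Step 4**
Reactants: 9 3-[3-bromo-4-(methoxymethoxy)phenyl]-5,7-bis(methoxymethoxy)-6-(3-methylbut-2-enyl)-4H-chromen-4-one
Product: 10 3-(3-bromo-4-hydroxyphenyl)-5,7-dihydroxy-6-(3-methylbut-2-enyl)-4H-chromen-4-one
Conditions: 3 M HCl (aq), MeOH, 55 °C
Reagents that add atoms: none
Why: Acid-catalysed methanolysis of the three MOM acetals (acetal cleavage); short exposure is the usual way to unmask C-prenylated isoflavones before the prenyl group can close onto a flanking phenol, and the aryl bromide and chromone are inert.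

**Step 5**
Reactants: 10 3-(3-bromo-4-hydroxyphenyl)-5,7-dihydroxy-6-(3-methylbut-2-enyl)-4H-chromen-4-one; 11 2-methylbut-3-en-2-ol; 12 9-borabicyclo[3.3.1]nonane (9-BBN)
Product: 14 Coloratanin A, 5,7-dihydroxy-3-[4-hydroxy-3-(3-hydroxy-3-methylbutyl)phenyl]-6-(3-methylbut-2-enyl)-4H-chromen-4-one, via alkylborane 13 (not isolated)
Conditions: 11, 12, THF, 0 °C → rt; then aq K3PO4, 10, Pd(OAc)2, SPhos, THF–DMF, 65 °C
Reagents that add atoms: none
Why: Anti-Markovnikov hydroboration puts boron on the terminal CH2 of 11 (the tertiary OH is borylated with loss of H2), and B-alkyl Suzuki–Miyaura coupling transfers the primary alkyl group to the aryl bromide after oxidative addition of zerovalent palladium; leftover B–H is destroyed by the aqueous base before 10 is added, so the prenyl alkene is untouched, and no stereocentre is formed.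

**Compound list**
1 | phloroglucinol (benzene-1,3,5-triol) | Oc1cc(O)cc(O)c1 | starting material
2 | 2-(3-bromo-4-hydroxyphenyl)acetic acid | OC(=O)Cc1ccc(O)c(Br)c1 | starting material
3 | 2-(3-bromo-4-hydroxyphenyl)-1-(2,4,6-trihydroxyphenyl)ethan-1-one | O=C(Cc1ccc(O)c(Br)c1)c1c(O)cc(O)cc1O | intermediate
4 | prenyl bromide (1-bromo-3-methylbut-2-ene) | CC(C)=CCBr | starting material
5 | 2-[3-bromo-4-(methoxymethoxy)phenyl]-1-[2-hydroxy-4,6-bis(methoxymethoxy)phenyl]ethan-1-one | O=C(Cc1ccc(OCOC)c(Br)c1)c1c(O)cc(OCOC)cc1OCOC | intermediate (not isolated)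
6 | 2-[3-bromo-4-(methoxymethoxy)phenyl]-1-[2,4-bis(methoxymethoxy)-6-(3-methylbut-2-enyloxy)phenyl]ethan-1-one | O=C(Cc1ccc(OCOC)c(Br)c1)c1c(OCC=C(C)C)cc(OCOC)cc1OCOC | intermediate
7 | (E)-2-[3-bromo-4-(methoxymethoxy)phenyl]-3-(dimethylamino)-1-[2,4-bis(methoxymethoxy)-6-(3-methylbut-2-enyloxy)phenyl]prop-2-en-1-one | CN(C)/C=C(\c1ccc(OCOC)c(Br)c1)C(=O)c1c(OCC=C(C)C)cc(OCOC)cc1OCOC | intermediate (not isolated)
8 | (E)-2-[3-bromo-4-(methoxymethoxy)phenyl]-3-(dimethylamino)-1-[6-hydroxy-2,4-bis(methoxymethoxy)-3-(3-methylbut-2-enyl)phenyl]prop-2-en-1-one | CN(C)/C=C(\c1ccc(OCOC)c(Br)c1)C(=O)c1c(O)cc(OCOC)c(CC=C(C)C)c1OCOC | intermediate (not isolated)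
9 | 3-[3-bromo-4-(methoxymethoxy)phenyl]-5,7-bis(methoxymethoxy)-6-(3-methylbut-2-enyl)-4H-chromen-4-one | CC(C)=CCc1c(OCOC)cc2occ(-c3ccc(OCOC)c(Br)c3)c(=O)c2c1OCOC | intermediate
10 | 3-(3-bromo-4-hydroxyphenyl)-5,7-dihydroxy-6-(3-methylbut-2-enyl)-4H-chromen-4-one | CC(C)=CCc1c(O)cc2occ(-c3ccc(O)c(Br)c3)c(=O)c2c1O | intermediate
11 | 2-methylbut-3-en-2-ol | CC(C)(O)C=C | starting material
12 | 9-borabicyclo[3.3.1]nonane (9-BBN) | B1C2CCCC1CCC2 | starting material
13 | 9-{3-methyl-3-[(9-borabicyclo[3.3.1]nonan-9-yl)oxy]butyl}-9-borabicyclo[3.3.1]nonane | CC(C)(CCB1C2CCCC1CCC2)OB1C2CCCC1CCC2 | intermediate (not isolated)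
14 | Coloratanin A, 5,7-dihydroxy-3-[4-hydroxy-3-(3-hydroxy-3-methylbutyl)phenyl]-6-(3-methylbut-2-enyl)-4H-chromen-4-one | CC(C)=CCc1c(O)cc2occ(-c3ccc(O)c(CCC(C)(C)O)c3)c(=O)c2c1O | target

**Step count and risks**
Total steps: 5. Longest linear sequence: 5 (1 → 3 → 6 → 9 → 10 → 14).

The three steps most likely to fail:

Step 3 (the proposed new relay). The ortho-dienone may enolise to a 1,1-dimethylallyl phenol instead of undergoing the Cope shift, or enaminone 7 may not survive 200 °C. The fallback sets out from 6 and runs the two known operations separately. Heating 6 in PhNEt2 at 200 °C (thermal para-Claisen–Cope rearrangement of the aryl prenyl ether) gives the rearranged phenol ketone F1. Treating F1 with Me2NCH(OMe)2 in toluene at 90 °C (standard enaminone annulation of a 2-hydroxydeoxybenzoin, passing through 8) comes back to the route at 9.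

Step 4 (acid with a prenyl group between two phenols). The prenyl group may close onto O-5 or O-7 to give a dimethylchroman. The fallback gives up the protecting groups and sets out from 3. Ring C is closed first with Me2NCH(OMe)2 in THF, through the enaminone F2, to give 3′-bromogenistein F3. The sodium salt of F3 is then C-prenylated with 4 (NaOMe, MeOH, 0 °C → rt). This is the known direct nuclear prenylation of 5,7-dihydroxyisoflavones; it gives the 6-prenyl compound as the main C-alkylated product in low yield, beside the 8-isomer and O-ethers that are removed by chromatography. It comes back to the route at 10.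

Step 5 (alkylborane coupling on a free triphenol). Protodebromination or β-hydride loss may win over coupling at the electron-rich ortho-bromophenoxide. The fallback sets out from 10 and uses a Heck reaction with 11 (Pd(OAc)2, P(o-tol)3, Et3N, DMF, 100 °C) to give the (E)-allylic alcohol F4. Hydrogenation of only its disubstituted styrene double bond with H2 and RhCl(PPh3)3 (benzene–EtOH, rt) leaves the trisubstituted prenyl alkene and the chromone C2=C3 bond, and comes back to the route at 14.

**Further compounds**
F1 | step 3 | 2-[3-bromo-4-(methoxymethoxy)phenyl]-1-[6-hydroxy-2,4-bis(methoxymethoxy)-3-(3-methylbut-2-enyl)phenyl]ethan-1-one | O=C(Cc1ccc(OCOC)c(Br)c1)c1c(O)cc(OCOC)c(CC=C(C)C)c1OCOC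
F2 | step 4 | (E)-2-(3-bromo-4-hydroxyphenyl)-3-(dimethylamino)-1-(2,4,6-trihydroxyphenyl)prop-2-en-1-one | CN(C)/C=C(\c1ccc(O)c(Br)c1)C(=O)c1c(O)cc(O)cc1O
F3 | step 4 | 3′-bromogenistein, 3-(3-bromo-4-hydroxyphenyl)-5,7-dihydroxy-4H-chromen-4-one | Oc1cc(O)c2c(c1)occ(-c1ccc(O)c(Br)c1)c2=O
F4 | step 5 | (E)-5,7-dihydroxy-3-[4-hydroxy-3-(3-hydroxy-3-methylbut-1-enyl)phenyl]-6-(3-methylbut-2-enyl)-4H-chromen-4-one | CC(C)=CCc1c(O)cc2occ(-c3ccc(O)c(/C=C/C(C)(C)O)c3)c(=O)c2c1O
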